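The route rests on the sp3–sp2 bond between C8 and C7 of the diterpenyl chain (C1 = OCH2; ring atoms primed). A Negishi coupling of a primary alkylzinc iodide, whose ring stereocentre C1' is set by CBS reduction and Claisen chirality transfer, with an (E)-2-iodoalkene that already carries the allylic α-linolenate joins both halves in the last operation and gives the trisubstituted C6=C7 olefin with retention of geometry. The step exploits that C8 is a primary carbon insulated from C1' of the cyclohexene ring by C9, while C7 is a methyl-bearing vinyl carbon whose E geometry is established earlier in the route by syn-hydrozirconation of a 2-alkyne.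

Key step: step 10

Remark: the ring stereocentre is read as (S) (priority C2' > C6' > side chain > H); 2,4,4-trimethylcyclohex-2-en-1-one, geranyl acetate and α-linolenic acid are taken as commercial.

Step 1
Reactants: 1 2,4,4-trimethylcyclohex-2-en-1-one
Product: 2 (1R)-2,4,4-trimethylcyclohex-2-en-1-ol
Conditions: (S)-2-methyl-CBS-oxazaborolidine (10 mol %), BH3·SMe2, THF, −20 °C; MeOH quench
Reagents that add atoms: none
Why: Corey–Bakshi–Shibata reduction; the 2-methylalkenyl arm should act as the large group and C6H2 as the small one, so the (S)-catalyst should deliver hydride in the sense that turns acetophenone into (R)-1-phenylethanol and set the (R)-carbinol by 1,2-reduction only.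

Step 2
Reactants: 2 (1R)-2,4,4-trimethylcyclohex-2-en-1-ol
Product: 4 ethyl 2-[(1S)-2,6,6-trimethylcyclohex-2-en-1-yl]acetate, via ketene acetal 3 (not isolated)
Conditions: MeC(OEt)3 (excess), EtCO2H (cat.), 140 °C, EtOH distilled off
Reagents that add atoms: triethyl orthoacetate CC(OCC)(OCC)OCC
Why: Johnson–Claisen rearrangement; the [3,3] shift of 3 is suprafacial, so the new C–C bond should form at the old C3 on the ring face that carried the C1–O bond, transferring the (R)-carbinol chirality to the (S)-configured ring CH and moving the olefin to C2'=C3'.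

Step 3
Reactants: 4 ethyl 2-[(1S)-2,6,6-trimethylcyclohex-2-en-1-yl]acetate
Product: 5 2-[(1S)-2,6,6-trimethylcyclohex-2-en-1-yl]ethan-1-ol
Conditions: LiAlH4, Et2O, 0 °C
Reagents that add atoms: none
Why: Hydride reduction of an ester to the primary alcohol; the stereocentre is β to the carbonyl and cannot epimerise, and the trisubstituted olefin is inert.

Step 4
Reactants: 5 2-[(1S)-2,6,6-trimethylcyclohex-2-en-1-yl]ethan-1-ol
Product: 6 (6S)-6-(2-iodoethyl)-1,5,5-trimethylcyclohex-1-ene
Conditions: I2, PPh3, imidazole, CH2Cl2, 0 → 25 °C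
Reagents that add atoms: iodine II
Why: Appel-type (Garegg–Samuelsson) iodination; iodide should displace the alkoxyphosphonium group at the unhindered primary carbon by SN2.

Step 5
Reactants: 7 geranyl acetate, (2E)-3,7-dimethylocta-2,6-dien-1-yl acetate
Product: 9 (2E)-3-methyl-6-oxohex-2-en-1-yl acetate, via ozonide 8 (not isolated)
Conditions: O3 (1 equiv), CH2Cl2, −78 °C; then PPh3, −78 → 25 °C
Reagents that add atoms: ozone [O-][O+]=O
Why: Chemoselective ozonolysis; the remote 6,7-olefin is more electron-rich than the 2,3-olefin, which the allylic acetoxy group deactivates, so one equivalent of ozone should cleave only the terminal isopropylidene and keep the E geometry of C2=C3.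

Step 6
Reactants: 9 (2E)-3-methyl-6-oxohex-2-en-1-yl acetate
Product: 11 (2E)-3-methylhept-2-en-6-yn-1-ol, via alkynyl acetate 10 (not isolated)
Conditions: MeC(O)C(N2)P(O)(OMe)2, K2CO3, MeOH, 0 → 25 °C
Reagents that add atoms: dimethyl (1-diazo-2-oxopropyl)phosphonate CC(=O)C(=[N+]=[N-])P(=O)(OC)OC
Why: Seyferth–Gilbert homologation in the Ohira–Bestmann form; the aldehyde should give the terminal alkyne, and the same K2CO3/MeOH medium should methanolyse the acetate.

Step 7
Reactants: 11 (2E)-3-methylhept-2-en-6-yn-1-ol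
Product: 13 (2E)-3-methyloct-2-en-6-yn-1-ol, via dilithio alkoxide-acetylide 12 (not isolated)
Conditions: n-BuLi (2.1 equiv), THF, −78 → 0 °C; then MeI (1.05 equiv), DMPU, −78 → 25 °C
Reagents that add atoms: iodomethane CI
Why: Dianion alkylation; the acetylide carbon is far more nucleophilic than the lithium alkoxide oxygen, so one equivalent of iodomethane should methylate carbon only.

Step 8
Reactants: 13 (2E)-3-methyloct-2-en-6-yn-1-ol
Product: 15 (2E,6E)-7-iodo-3-methylocta-2,6-dien-1-ol, via alkenylzirconocene 14 (not isolated)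
Conditions: Cp2Zr(H)Cl (3 equiv), THF, 25 → 50 °C; then I2, 0 °C
Reagents that add atoms: iodine II
Why: Hydrozirconation with the Schwartz reagent followed by iodinolysis; syn addition of Zr–H and equilibration with excess reagent should place zirconium on the methyl-bearing alkyne carbon, and C–Zr to C–I exchange with retention should give the (E)-2-iodoalkene, the hydroxyl being masked in the flask as its zirconium alkoxide.

Step 9
Reactants: 15 (2E,6E)-7-iodo-3-methylocta-2,6-dien-1-ol; 16 α-linolenic acid, (9Z,12Z,15Z)-octadeca-9,12,15-trienoic acid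
Product: 17 (2E,6E)-7-iodo-3-methylocta-2,6-dien-1-yl (9Z,12Z,15Z)-octadeca-9,12,15-trienoate
Conditions: DCC, DMAP (cat.), CH2Cl2, 0 → 25 °C, dark
Reagents that add atoms: none
Why: Steglich esterification; the neutral carbodiimide/DMAP acylation of a primary allylic alcohol should leave the skipped Z,Z,Z-triene and the vinyl iodide untouched.

Step 10
Reactants: 6 (6S)-6-(2-iodoethyl)-1,5,5-trimethylcyclohex-1-ene; 17 (2E,6E)-7-iodo-3-methylocta-2,6-dien-1-yl (9Z,12Z,15Z)-octadeca-9,12,15-trienoate
Product: 19 (2E,6E)-3,7-dimethyl-9-[(1S)-2,6,6-trimethylcyclohex-2-en-1-yl]nona-2,6-dien-1-yl (9Z,12Z,15Z)-octadeca-9,12,15-trienoate, via alkylzinc iodide 18 (not isolated)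
Conditions: Zn dust (BrCH2CH2Br/Me3SiCl-activated), LiCl, THF, 40 °C; then 17, PdCl2(dppf) (5 mol %), THF, 25 °C, dark
Reagents that add atoms: none
Why: Negishi sp3–sp2 cross-coupling: zinc inserts into the primary C–I bond of 6 to give 18, zerovalent palladium (formed from PdCl2(dppf) by the organozinc) adds oxidatively to the vinylic C–I bond of 17 with retention, the alkyl group is transferred from zinc, and reductive elimination forms the C7–C8 bond. The closest known reaction type is the palladium-catalysed coupling of primary alkylzinc halides with trisubstituted (E)-alkenyl iodides. No ring is closed and no stereocentre is created; the E geometry of C6=C7 is carried over from 17, and the ring stereocentre C1', γ to zinc, is not involved. The step needs chemoselectivity for the vinyl iodide over the allylic ester and the skipped triene: oxidative addition to C(sp2)–I should be much faster than ionisation of the allylic carboxylate, organozincs do not add to esters at 25 °C, and the wide-bite-angle dppf ligand should favour reductive elimination over β-hydride elimination.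

Compound list
1 | 2,4,4-trimethylcyclohex-2-en-1-one | CC1=CC(C)(C)CCC1=O | starting material
2 | (1R)-2,4,4-trimethylcyclohex-2-en-1-ol | O[C@H]1C(C)=CC(C)(C)CC1 | intermediate
3 | (6R)-6-[(1-ethoxyethenyl)oxy]-1,3,3-trimethylcyclohex-1-ene (ketene acetal, not isolated) | C=C(OCC)O[C@H]1C(C)=CC(C)(C)CC1 | intermediate
4 | ethyl 2-[(1S)-2,6,6-trimethylcyclohex-2-en-1-yl]acetate | CCOC(=O)C[C@@H]1C(C)=CCCC1(C)C | intermediate
5 | 2-[(1S)-2,6,6-trimethylcyclohex-2-en-1-yl]ethan-1-ol | OCC[C@@H]1C(C)=CCCC1(C)C | intermediate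
6 | (6S)-6-(2-iodoethyl)-1,5,5-trimethylcyclohex-1-ene | ICC[C@@H]1C(C)=CCCC1(C)C | intermediate
7 | geranyl acetate, (2E)-3,7-dimethylocta-2,6-dien-1-yl acetate | CC(=O)OC/C=C(\C)CCC=C(C)C | starting material
8 | (2E)-5-(5,5-dimethyl-1,2,4-trioxolan-3-yl)-3-methylpent-2-en-1-yl acetate (ozonide, not isolated) | CC(=O)OC/C=C(\C)CCC1OOC(C)(C)O1 | intermediate
9 | (2E)-3-methyl-6-oxohex-2-en-1-yl acetate | CC(=O)OC/C=C(\C)CCC=O | intermediate
10 | (2E)-3-methylhept-2-en-6-yn-1-yl acetate (not isolated) | CC(=O)OC/C=C(\C)CCC#C | intermediate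
11 | (2E)-3-methylhept-2-en-6-yn-1-ol | OC/C=C(\C)CCC#C | intermediate
12 | lithium (2E)-7-lithio-3-methylhept-2-en-6-yn-1-olate (not isolated) | [Li]OC/C=C(\C)CCC#C[Li] | intermediate
13 | (2E)-3-methyloct-2-en-6-yn-1-ol | OC/C=C(\C)CCC#CC | intermediate
14 | O-zirconated (2E,6E)-7-[chlorobis(cyclopentadienyl)zirconio]-3-methylocta-2,6-dien-1-olate (not isolated; cyclopentadienyl rings drawn σ-bonded) | Cl[Zr](OC/C=C(\C)CC/C=C(\C)[Zr](Cl)(C1C=CC=C1)C1C=CC=C1)(C1C=CC=C1)C1C=CC=C1 | intermediate
15 | (2E,6E)-7-iodo-3-methylocta-2,6-dien-1-ol | OC/C=C(\C)CC/C=C(\C)I | intermediate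
16 | α-linolenic acid, (9Z,12Z,15Z)-octadeca-9,12,15-trienoic acid | CC/C=C\C/C=C\C/C=C\CCCCCCCC(=O)O | starting material
17 | (2E,6E)-7-iodo-3-methylocta-2,6-dien-1-yl (9Z,12Z,15Z)-octadeca-9,12,15-trienoate | CC/C=C\C/C=C\C/C=C\CCCCCCCC(=O)OC/C=C(\C)CC/C=C(\C)I | intermediate
18 | iodo{2-[(1S)-2,6,6-trimethylcyclohex-2-en-1-yl]ethyl}zinc (not isolated) | I[Zn]CC[C@@H]1C(C)=CCCC1(C)C | intermediate
19 | (2E,6E)-3,7-dimethyl-9-[(1S)-2,6,6-trimethylcyclohex-2-en-1-yl]nona-2,6-dien-1-yl (9Z,12Z,15Z)-octadeca-9,12,15-trienoate | CC/C=C\C/C=C\C/C=C\CCCCCCCC(=O)OC/C=C(\C)CC/C=C(\C)CC[C@@H]1C(C)=CCCC1(C)C | target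

Total step count: 10. Longest linear sequence: 6 steps (steps 5 to 10); the ring branch (steps 1 to 4) joins at step 10.

Steps most likely to fail

Step 10. Ionisation of the allylic ester by zerovalent palladium, β-hydride elimination from the alkylpalladium intermediate, or protonation and homocoupling of the organozinc may erode the coupling. The fallback sets out from 6 and 15 and comes back at 19. It couples before the ester is in place and uses boron in place of zinc. Iodide 6 would be lithiated (t-BuLi, Et2O, −78 °C) and trapped with B-methoxy-9-BBN to give the lithium B-alkyl-B-methoxy-9-borabicyclononane borinate F1. A B-alkyl Suzuki–Miyaura coupling of F1 with the free alcohol 15 (PdCl2(dppf), AsPh3, Cs2CO3, DMF/H2O, 25 °C) should give (2E,6E)-3,7-dimethyl-9-[(1S)-2,6,6-trimethylcyclohex-2-en-1-yl]nona-2,6-dien-1-ol F2, whose free allylic hydroxyl cannot ionise. Steglich esterification of F2 with 16 (DCC, DMAP, CH2Cl2) would then give 19.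

Step 8. Incomplete regiocontrol of the hydrozirconation (zirconium ending up at C6), or competing protonolysis of the alkenylzirconium, may give the wrong or no vinyl iodide. The fallback sets out from 9 and comes back at 19; it avoids the alkyne altogether. Aldehyde 9 would be converted with PPh3/BrCCl3 (CH2Cl2) into (2E)-7,7-dichloro-3-methylhepta-2,6-dien-1-yl acetate F3. A palladium-catalysed trans-selective monoalkylation of F3 with alkylzinc 18 (PdCl2(DPEphos), THF/DMF) should replace only the chloride trans to the chain and give (2E,6Z)-7-chloro-3-methyl-9-[(1S)-2,6,6-trimethylcyclohex-2-en-1-yl]nona-2,6-dien-1-yl acetate F4. Methylation of F4 with retention (Me2Zn, Pd(P(t-Bu)3)2, THF) should give the diterpenyl acetate F5. Methanolysis (K2CO3, MeOH) would give the alcohol F2, and esterification with 16 as above would give 19.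

Step 5. Over-oxidation by cleavage of the 2,3-olefin, or incomplete conversion, may lower the supply of aldehyde. The fallback sets out from 7 and comes back at 9. Epoxidation of the more electron-rich 6,7-olefin (mCPBA, CH2Cl2, 0 °C) would give racemic (2E)-5-(3,3-dimethyloxiran-2-yl)-3-methylpent-2-en-1-yl acetate F6. Cleavage of F6 with H5IO6 (THF/H2O, 0 °C) would give 9.

Further compounds
F1 | step 10 | lithium B-methoxy-B-{2-[(1S)-2,6,6-trimethylcyclohex-2-en-1-yl]ethyl}-9-borabicyclo[3.3.1]nonane borinate | [Li+].CO[B-]1(CC[C@@H]2C(C)=CCCC2(C)C)C3CCCC1CCC3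
F2 | step 10 | (2E,6E)-3,7-dimethyl-9-[(1S)-2,6,6-trimethylcyclohex-2-en-1-yl]nona-2,6-dien-1-ol | OC/C=C(\C)CC/C=C(\C)CC[C@@H]1C(C)=CCCC1(C)C
F3 | step 8 | (2E)-7,7-dichloro-3-methylhepta-2,6-dien-1-yl acetate | CC(=O)OC/C=C(\C)CCC=C(Cl)Cl
F4 | step 8 | (2E,6Z)-7-chloro-3-methyl-9-[(1S)-2,6,6-trimethylcyclohex-2-en-1-yl]nona-2,6-dien-1-yl acetate | CC(=O)OC/C=C(\C)CC/C=C(\Cl)CC[C@@H]1C(C)=CCCC1(C)C
F5 | step 8 | (2E,6E)-3,7-dimethyl-9-[(1S)-2,6,6-trimethylcyclohex-2-en-1-yl]nona-2,6-dien-1-yl acetate | CC(=O)OC/C=C(\C)CC/C=C(\C)CC[C@@H]1C(C)=CCCC1(C)C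
F6 | step 5 | (2E)-5-(3,3-dimethyloxiran-2-yl)-3-methylpent-2-en-1-yl acetate (racemic epoxide) | CC(=O)OC/C=C(\C)CCC1OC1(C)C
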